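| setting | alder | elm | larch | flask |
|---|---|---|---|---|
| left-handed substrate | 5 mM | 5 mM | 7.5 mM | 5.0 mM |
| right-handed substrate | 5 mM | 5 mM | 7.5 mM | 5.0 mM |
| reagent | 11 mM (fed, over 1.5 s) | 11 mM (fed, over 1.5 s) | 11 mM (fed, over 1.5 s) | 11.0 mM (fed, over 1.5 s) |
| free catalyst | 12 µM | 50 µM | 25 µM | 25 µM |
| remark | run made earlier | run made earlier | run made earlier |  |
| time |  |  |  | 2.5 min |

| run | time / min | left-handed product / % | right-handed product / % |
|---|---|---|---|
| alder | 0.200 | 28.1 | 14.2 |
| alder | 0.333 | 36.4 | 19.7 |
| alder | 0.500 | 36.9 | 20.6 |
| alder | 0.667 | 40.0 | 22.7 |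
| alder | 1.00 | 41.8 | 23.8 |
| alder | 1.50 | 40.8 | 24.8 |
| alder | 2.50 | 40.5 | 23.8 |
| elm | 0.167 | 38.3 | 25.1 |
| elm | 0.417 | 47.0 | 34.8 |
| elm | 0.667 | 50.7 | 35.7 |
| elm | 1.00 | 52.4 | 36.1 |
| elm | 1.50 | 54.2 | 40.0 |
| elm | 2.00 | 53.5 | 37.2 |
| elm | 2.50 | 51.9 | 38.3 |
| larch | 0.500 | 40.6 | 25.5 |
| larch | 1.00 | 42.9 | 23.9 |
| larch | 1.50 | 40.9 | 26.5 |
| larch | 2.00 | 42.0 | 24.7 |
| larch | 2.50 | 41.6 | 24.9 |

(readings scatter by 1 percentage point)

- free catalyst is single-handed; left-handed substrate and right-handed substrate are mirror images of each other, charged as a racemate, each of them at the stated concentration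
- an excess is the difference of the two amounts in percent of their sum
- an excess is below zero if the other one leads

* excess of left-handed product over right-handed product in the product at 3.0 s
* excess of left-handed product over right-handed product in the product at 2.5 min
* part of the left-handed substrate and right-handed substrate charged together that has reacted at 2.5 min

I take it that each product costs one reagent and one substrate of either hand, so once the feed is in, c(reagent) − c(substrates), with both hands counted together, stays constant in a flask: this is my invariant. Yet the alder run levels off at 65.2% product, the mean of its last 3 readings, with 4.48 mM of reagent and 3.48 mM of substrates unused by this count.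

So I follow one free catalyst molecule, whose fork at each moment is another turnover or loss from work. Two times compete: its working life τ, and the reaction time t = 1/(k · c(free catalyst) · c(reagent)), both at the charge, with the two hands treated as one k. Their ratio Λ = τ/t, a Damköhler number and the reach of the charge, is what I carry, and if the working life is taken as a first-order decay, the invariant turns it into:

ln[(c(reagent)/c(substrates)) at the end ÷ the same at the start] = Λ · (c(reagent) − c(substrates)) / c(reagent at the start)

Likewise taking the plateaus 91.7% for elm and 66.9% for larch, the readings give Λ: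

alder 1.73, larch 3.64, elm 7.65

From alder to elm Λ grows 4.42-fold while the free catalyst charge grows 4.17-fold. The flask has larch's free catalyst and reagent, so I carry larch's Λ over:

end ratio 1.53, reacted 81.2%

The forecast gives 37%, 20.5% and 79%, the last by its words “interpolating on catalyst gives about 79%”.

The flask gives excesses of 35.4% at 3.0 s and 21.4% at 2.5 min, with 80.5% reacted. At 2.50 min it still holds 26.8% of its reagent, while spent catalyst stands at >99.9% of the catalyst charged. Through the invariant, my reckoning with Λ gives 26.2% of the reagent for this flask.

    reagent + free catalyst + left-handed substrate → free catalyst + left-handed product (k = 1.30 × 10⁶ L² mol⁻² s⁻¹)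
    reagent + free catalyst + right-handed substrate → free catalyst + right-handed product (k = 5.60 × 10⁵ L² mol⁻² s⁻¹)
    left-handed substrate ⇌ right-handed substrate (k = 0.0110 s⁻¹)
    2 free catalyst ⇌ resting dimer, settled at all times (K = 27000 L mol⁻¹)
    free catalyst → spent catalyst (k = 0.0630 s⁻¹)

A neighbour flask gets 6.6 mM of reagent with the same free catalyst, so Λ scales to 2.18, the end ratio is 0.214, and I reckon 56.7% reacted. The computed neighbour flask gives 57.0%.

Readings and results were generated by integration with made-up constants; scatter was added.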